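**Strategy.** Gibberellane numbering is used. The plan rests on reading ring C (C8, C9, C11, C12, C13, C14), fused to cyclopentane ring B at the C8–C9 bond and carrying the quaternary C8, as a cyclohexene retron. One thermal intramolecular Diels–Alder reaction joins a C9=C11–C12=C13 diene on C10 to a C8=C14 alkene held three atoms away (C10–C5–C6) on a finished ring A; it makes the C8–C9 and C13–C14 bonds, closes rings B and C together and sets C8 and C9. The precursor is a monocyclic cyclohexane with a 1-benzyloxybutadienyl arm and an ester-bearing arm that ends in a 1,1-disubstituted alkene. Ring D then closes by a radical 5-exo-dig step, and C20 is oxidised last.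

Key step: step 13

Remark: the aldehyde–acid form drawn for the target equilibrates with its 19,20-lactol; this does not change the route. α/β refer to the usual gibberellin drawing (C20 α, H5 β, H9 β).

**Step 1**
Reactants: 1 2-methylenepropane-1,3-diol
Product: 2 2-{[tert-butyl(diphenyl)silyl]oxymethyl}prop-2-en-1-ol
Conditions: NaH (1.0 equiv), THF, 0 °C; TBDPSCl
Reagents that add atoms: tert-butyl(chloro)diphenylsilane, CC(C)(C)[Si](Cl)(c1ccccc1)c1ccccc1
Why: Monosilylation of a symmetric diol through its monosodium alkoxide (Williamson-type O-silylation, McDougal protocol) should stop after one silyl group; no stereocentre is involved.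

**Step 2**
Reactants: 2 2-{[tert-butyl(diphenyl)silyl]oxymethyl}prop-2-en-1-ol
Product: 3 2-{[tert-butyl(diphenyl)silyl]oxymethyl}prop-2-enal
Conditions: MnO2, CH2Cl2, rt
Reagents that add atoms: none
Why: Allylic alcohol oxidation with MnO2 stops at the enal, which is used without storage.

**Step 3**
Reactants: 3 2-{[tert-butyl(diphenyl)silyl]oxymethyl}prop-2-enal; 4 (E)-3-(tert-butyldimethylsilyloxy)-N,N-dimethylbuta-1,3-dien-1-amine (Rawal diene)
Product: 6 (R)-1-{[tert-butyl(diphenyl)silyl]oxymethyl}-4-oxocyclohex-2-ene-1-carbaldehyde, via amino silyl enol ether cycloadduct 5 (not isolated)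
Conditions: α,α,α′,α′-tetra(1-naphthyl)-2,2-dimethyl-1,3-dioxolane-4,5-dimethanol (20 mol%, the enantiomer that gives (R)-6), toluene, −80 °C; then AcCl, CH2Cl2, −78 °C → rt
Reagents that add atoms: none
Why: The hydrogen-bond-catalysed enantioselective Diels–Alder reaction of a 1-amino-3-siloxydiene with an α-substituted acrolein (the chiral diol activates the aldehyde through a hydrogen bond and shields one of its faces) should set C10 by catalyst control, and acetyl chloride then expels the amine as its acetamide and unmasks the enone.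

**Step 4**
Reactants: 6 (R)-enone aldehyde
Product: 7 (R)-4-(dimethoxymethyl)-4-{[tert-butyl(diphenyl)silyl]oxymethyl}cyclohex-2-en-1-one
Conditions: HC(OMe)3, MeOH, PPTS (cat.), rt
Reagents that add atoms: trimethyl orthoformate, COC(OC)OC
Why: Acid-catalysed acetalisation is selective for the aldehyde over the conjugated ketone and makes the future C9 carbon the larger, branched substituent on C10.

**Step 5**
Reactants: 7 acetal enone
Product: 8 (R)-4-(dimethoxymethyl)-2-iodo-4-{[tert-butyl(diphenyl)silyl]oxymethyl}cyclohex-2-en-1-one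
Conditions: I2, pyridine, CH2Cl2, rt
Reagents that add atoms: iodine, II
Why: α-Iodination of the enone by conjugate addition of pyridine, iodination of the enolate and elimination (Johnson protocol) functionalises C4 only.

**Step 6**
Reactants: 8 iodoenone
Product: 9 methyl (R)-3-(dimethoxymethyl)-3-{[tert-butyl(diphenyl)silyl]oxymethyl}-6-oxocyclohex-1-ene-1-carboxylate
Conditions: CO (1 atm), MeOH, Pd(OAc)2, PPh3, Et3N, DMF, 60 °C
Reagents that add atoms: carbon monoxide, [C-]#[O+]; methanol, CO
Why: Palladium-catalysed methoxycarbonylation of the vinyl iodide (oxidative addition, CO insertion, methanolysis) installs C19 and gives the doubly activated alkylidene β-keto ester needed for step 8.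

**Step 7**
Reactants: 10 4-(benzyloxy)butan-2-one; 11 trimethyl phosphonoacetate
Product: 12 methyl (E)-5-(benzyloxy)-3-methylpent-2-enoate
Conditions: NaH, THF, 0 °C → rt; chromatographic removal of the (Z)-isomer
Reagents that add atoms: none
Why: Horner–Wadsworth–Emmons olefination gives mainly the (E)-enoate, whose methyl group is cis to the ester as needed for syn γ-deprotonation.

**Step 8**
Reactants: 9 alkylidene β-keto ester; 12 methyl (E)-5-(benzyloxy)-3-methylpent-2-enoate
Product: 15 ring A β-keto diester (C3 ketone; C4 β-methyl and α-CO2Me; C5 α side chain CH(CO2Me)C(=CH2)CH2CH2OBn; C10 β-CH(OMe)2 and α-CH2OTBDPS), via lithium dienolate 13 (not isolated), via lithium enolate of the Michael adduct 14 (not isolated)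
Conditions: LiN(iPr)2, THF, −78 °C; add 9, −78 → −40 °C; MeI, DMPU, −40 → 0 °C
Reagents that add atoms: iodomethane, CI
Why: Kinetic γ-deprotonation of 12 gives a dienolate that adds through its α-carbon (C6) in a Michael reaction to C5 from the face anti to the branched acetal on C10 (so C6 ends cis to C20), and the β-keto ester enolate is then C-methylated anti to the new C5 substituent (C19 α, C18 β); C6 is expected as drawn from a chelated closed transition state and remains epimerisable next to its ester.

**Step 9**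
Reactants: 15 ring A β-keto diester
Product: 17 3β-(tert-butyldimethylsilyloxy) diester, via potassium alkoxide 16 (not isolated)
Conditions: K[HB(s-Bu)3], THF, −78 °C; then TBSOTf, −78 → 0 °C
Reagents that add atoms: tert-butyldimethylsilyl trifluoromethanesulfonate, CC(C)(C)[Si](C)(C)OS(=O)(=O)C(F)(F)F
Why: The bulky hydride attacks the C3 ketone along the equatorial trajectory to give the axial 3β-alkoxide (Selectride reduction), which is silylated in the flask before retro-aldol cleavage can occur.

**Step 10**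
Reactants: 17 3β-silyloxy acetal
Product: 18 C9 aldehyde (C10 carries CHO and α-CH2OTBDPS)
Conditions: TsOH·H2O (cat.), acetone/H2O, rt
Reagents that add atoms: water, O
Why: Mild acid-catalysed acetal hydrolysis frees the non-enolisable neopentyl aldehyde while the hindered silyl ethers survive.

**Step 11**
Reactants: 18 C9 aldehyde
Product: 19 (E)-enal (C9=C11–C12HO on C10)
Conditions: Ph3P=CHCHO, toluene, 90 °C
Reagents that add atoms: (triphenylphosphoranylidene)acetaldehyde, O=CC=P(c1ccccc1)(c1ccccc1)c1ccccc1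
Why: Wittig reaction with the stabilised formylmethylene ylide gives the (E)-enal under neutral conditions that do not touch the acidic C6–H.

**Step 12**
Reactants: 19 (E)-enal
Product: 20 (1E,3E)-4-(benzyloxy)buta-1,3-dienyl triene (BnO–C13H=C12H–C11H=C9H–C10)
Conditions: BnOCH2PPh3Cl, NaN(SiMe3)2, THF, −78 → 0 °C
Reagents that add atoms: (benzyloxymethyl)triphenylphosphonium chloride, [Cl-].c1ccccc1COC[P+](c1ccccc1)(c1ccccc1)c1ccccc1
Why: Wittig reaction of the enal with an alkoxymethylene ylide gives the 1-alkoxy-1,3-diene; the enol ether geometry (drawn E) is of no consequence because C13 is planarised in step 18.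

**Step 13**
Reactants: 20 triene
Product: 21 tricyclic cycloadduct (rings A, B, C; C11=C12; C13 OBn; C8 β-CH2CH2OBn; H9 β)
Conditions: toluene (0.005 M), BHT, 180 °C, sealed tube
Reagents that add atoms: none
Why: Concerted, asynchronous thermal [4+2] cycloaddition (type 1 intramolecular Diels–Alder of a 1,3,8-nonatriene with a 1-alkoxybutadiene and an unactivated 1,1-disubstituted alkene), the closest known class being nonatriene cyclisations to hydrindenes. Ring C (six-membered) closes by the cycloaddition itself and ring B (five-membered) closes in the fused mode through the three-atom tether C10–C5–C6, with C8–C9 as the shared bond. C9 is fixed by the E geometry of C9=C11 together with the diene face attacked, C8 by the alkene face presented (tether C6 endo and C15 chain exo give the cis B/C junction), and C13 is left uncontrolled because it becomes a radical centre in step 18. The step needs the endo-tether transition state on the diene face that puts C11 on the side of C20 and the C15 chain away from C20. The substrate favours this because it is the only arrangement in which the bulky C15 chain is exo and avoids a 1,3-clash across the new ring B with the CH2OTBDPS group on C10; the trans-diequatorial ring A tether, however, has a built-in bias towards the trans-fused mode, so diastereomers must be expected and separated. Regiochemistry is fixed by the tether, and no other alkene is within reach of the diene.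

**Step 14**
Reactants: 21 tricyclic cycloadduct
Product: 22 saturated diol (C13 OH, C16 OH)
Conditions: H2 (1 atm), Pd/C, EtOAc, rt
Reagents that add atoms: none
Why: Heterogeneous hydrogenation saturates the disubstituted C11=C12 alkene and hydrogenolysis removes both benzyl ethers; no other reducible group is present.

**Step 15**
Reactants: 22 diol
Product: 23 C16 aldehyde with free C13 hydroxyl
Conditions: TEMPO (cat.), PhI(OAc)2 (1.1 equiv), CH2Cl2, rt
Reagents that add atoms: none
Why: Oxoammonium oxidation (TEMPO/PhI(OAc)2) is selective for the primary C16 alcohol over the secondary C13 alcohol and stops at the aldehyde, and the small excess of oxidant keeps any bridged lactol of the 13-epimer cis to the side chain from going on to a lactone.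

**Step 16**
Reactants: 23 hydroxy aldehyde
Product: 24 terminal alkyne (C8–C15H2–C16≡C17H) with free C13 hydroxyl
Conditions: Ohira–Bestmann reagent, K2CO3, MeOH, 0 °C → rt
Reagents that add atoms: dimethyl (1-diazo-2-oxopropyl)phosphonate, COP(=O)(OC)C(=[N+]=[N-])C(C)=O
Why: Seyferth–Gilbert homologation with the Ohira–Bestmann reagent turns the aldehyde into the alkyne that supplies C16 and C17, and the mild base lets C6 settle in its preferred configuration.

**Step 17**
Reactants: 24 hydroxy alkyne
Product: 25 C13 O-(imidazol-1-ylthiocarbonyl) derivative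
Conditions: 1,1'-thiocarbonyldiimidazole, DMAP (cat.), 1,2-dichloroethane, 70 °C
Reagents that add atoms: 1,1'-thiocarbonyldiimidazole, S=C(n1ccnc1)n1ccnc1
Why: Acylation of the only free hydroxyl gives the thiocarbonyl derivative needed for radical generation (Barton–McCombie activation).

**Step 18**
Reactants: 25 thiocarbonylimidazolide
Product: 26 tetracyclic exo-methylene diester (3β-OTBS, C20 OTBDPS)
Conditions: Bu3SnH (slow addition), AIBN, toluene, 110 °C
Reagents that add atoms: none
Why: Tin radical addition to the thiocarbonyl group releases the secondary C13 radical, which closes ring D by 5-exo-dig attack on C16 (radical cyclisation under Barton–McCombie conditions) and the vinyl radical takes hydrogen to give the exocyclic methylene; the two-carbon bridge can only form on the face of the C15 chain, so C13 is set whatever the configuration of 25.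

**Step 19**
Reactants: 26 bis-silyl ether
Product: 27 3β,20-diol dimethyl ester
Conditions: HF·pyridine, excess pyridine, THF, 0 °C → rt; crude product used at once
Reagents that add atoms: none
Why: Fluoride cleaves both silyl ethers under buffered conditions that leave the exocyclic alkene in place; because the 20-hydroxyl is 1,3-diaxial to the C19 ester and can close the 19,20-lactone, 27 is neither heated nor stored.

**Step 20**
Reactants: 27 diol
Product: 28 dimethyl ester of the target (C20 aldehyde, free 3β-OH)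
Conditions: TEMPO (cat.), PhI(OAc)2, CH2Cl2, rt
Reagents that add atoms: none
Why: The oxoammonium oxidant takes the primary neopentyl C20 alcohol of freshly made 27 to the aldehyde and leaves the hindered axial 3β-alcohol untouched.

**Step 21**
Reactants: 28 dimethyl ester of the target
Product: 29 the target gibberellin (3β-hydroxy-20-oxogibberell-16-ene-7,19-dioic acid)
Conditions: LiOH, THF/MeOH/H2O, rt → 45 °C; then 1 M HCl to pH 3
Reagents that add atoms: lithium hydroxide, [Li+].[OH-]
Why: Saponification of both methyl esters, the hindered C19 ester being attacked intramolecularly by the hydrate of the neighbouring C20 aldehyde; C6 equilibrates to the more stable configuration with the carboxyl anti to C4, and acidification gives the target.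

**Compound list**

1 | 2-methylenepropane-1,3-diol | C=C(CO)CO | starting material
2 | 2-{[tert-butyl(diphenyl)silyl]oxymethyl}prop-2-en-1-ol | C=C(CO)CO[Si](c1ccccc1)(c1ccccc1)C(C)(C)C | intermediate
3 | 2-{[tert-butyl(diphenyl)silyl]oxymethyl}prop-2-enal | C=C(C=O)CO[Si](c1ccccc1)(c1ccccc1)C(C)(C)C | intermediate
4 | (E)-3-(tert-butyldimethylsilyloxy)-N,N-dimethylbuta-1,3-dien-1-amine | C=C(O[Si](C)(C)C(C)(C)C)/C=C/N(C)C | starting material
5 | cycloadduct: 2-(dimethylamino)-4-(tert-butyldimethylsilyloxy)-1-(TBDPS-oxymethyl)cyclohex-3-ene-1-carbaldehyde, amine cis to CHO | O=C[C@]1(CO[Si](c2ccccc2)(c2ccccc2)C(C)(C)C)CCC(O[Si](C)(C)C(C)(C)C)=C[C@@H]1N(C)C | intermediate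
6 | (R)-1-{[tert-butyl(diphenyl)silyl]oxymethyl}-4-oxocyclohex-2-ene-1-carbaldehyde | O=C[C@]1(CO[Si](c2ccccc2)(c2ccccc2)C(C)(C)C)CCC(=O)C=C1 | intermediate
7 | (R)-4-(dimethoxymethyl)-4-(TBDPS-oxymethyl)cyclohex-2-en-1-one | COC(OC)[C@]1(CO[Si](c2ccccc2)(c2ccccc2)C(C)(C)C)CCC(=O)C=C1 | intermediate
8 | (R)-4-(dimethoxymethyl)-2-iodo-4-(TBDPS-oxymethyl)cyclohex-2-en-1-one | COC(OC)[C@]1(CO[Si](c2ccccc2)(c2ccccc2)C(C)(C)C)CCC(=O)C(I)=C1 | intermediate
9 | methyl (R)-3-(dimethoxymethyl)-3-(TBDPS-oxymethyl)-6-oxocyclohex-1-ene-1-carboxylate | COC(OC)[C@]1(CO[Si](c2ccccc2)(c2ccccc2)C(C)(C)C)CCC(=O)C(C(=O)OC)=C1 | intermediate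
10 | 4-(benzyloxy)butan-2-one | CC(=O)CCOCc1ccccc1 | starting material
11 | trimethyl phosphonoacetate | COC(=O)CP(=O)(OC)OC | starting material
12 | methyl (E)-5-(benzyloxy)-3-methylpent-2-enoate | COC(=O)/C=C(\C)CCOCc1ccccc1 | intermediate
13 | lithium dienolate of 12 | [Li]OC(OC)=CC(=C)CCOCc1ccccc1 | intermediate
14 | lithium enolate of the Michael adduct (C3–O–Li, C3=C4) | COC(OC)[C@]1(CO[Si](c2ccccc2)(c2ccccc2)C(C)(C)C)CCC(O[Li])=C(C(=O)OC)[C@H]1[C@@H](C(=C)CCOCc1ccccc1)C(=O)OC | intermediate
15 | ring A β-keto diester (4β-Me, 4α-CO2Me, 5α side chain, 10β-CH(OMe)2, 10α-CH2OTBDPS) | COC(OC)[C@]1(CO[Si](c2ccccc2)(c2ccccc2)C(C)(C)C)CCC(=O)[C@@](C)(C(=O)OC)[C@H]1[C@@H](C(=C)CCOCc1ccccc1)C(=O)OC | intermediate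
16 | potassium 3β-alkoxide of reduced 15 | COC(OC)[C@]1(CO[Si](c2ccccc2)(c2ccccc2)C(C)(C)C)CC[C@H]([O-])[C@@](C)(C(=O)OC)[C@H]1[C@@H](C(=C)CCOCc1ccccc1)C(=O)OC.[K+] | intermediate
17 | 3β-OTBS acetal diester | COC(OC)[C@]1(CO[Si](c2ccccc2)(c2ccccc2)C(C)(C)C)CC[C@H](O[Si](C)(C)C(C)(C)C)[C@@](C)(C(=O)OC)[C@H]1[C@@H](C(=C)CCOCc1ccccc1)C(=O)OC | intermediate
18 | C9 aldehyde | O=C[C@]1(CO[Si](c2ccccc2)(c2ccccc2)C(C)(C)C)CC[C@H](O[Si](C)(C)C(C)(C)C)[C@@](C)(C(=O)OC)[C@H]1[C@@H](C(=C)CCOCc1ccccc1)C(=O)OC | intermediate
19 | (E)-enal | O=C/C=C/[C@]1(CO[Si](c2ccccc2)(c2ccccc2)C(C)(C)C)CC[C@H](O[Si](C)(C)C(C)(C)C)[C@@](C)(C(=O)OC)[C@H]1[C@@H](C(=C)CCOCc1ccccc1)C(=O)OC | intermediate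
20 | (1E,3E)-4-(benzyloxy)butadienyl triene | c1ccccc1CO/C=C/C=C/[C@]1(CO[Si](c2ccccc2)(c2ccccc2)C(C)(C)C)CC[C@H](O[Si](C)(C)C(C)(C)C)[C@@](C)(C(=O)OC)[C@H]1[C@@H](C(=C)CCOCc1ccccc1)C(=O)OC | intermediate
21 | tricyclic cycloadduct (C11=C12, 13-OBn, 8β-CH2CH2OBn, 9β-H) | c1ccccc1COCC[C@]12C[C@@H](OCc3ccccc3)C=C[C@H]1[C@]1(CO[Si](c3ccccc3)(c3ccccc3)C(C)(C)C)CC[C@H](O[Si](C)(C)C(C)(C)C)[C@@](C)(C(=O)OC)[C@H]1[C@@H]2C(=O)OC | intermediate
22 | saturated 13,16-diol | OCC[C@]12C[C@@H](O)CC[C@H]1[C@]1(CO[Si](c3ccccc3)(c3ccccc3)C(C)(C)C)CC[C@H](O[Si](C)(C)C(C)(C)C)[C@@](C)(C(=O)OC)[C@H]1[C@@H]2C(=O)OC | intermediate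
23 | C16 aldehyde, 13-OH | O=CC[C@]12C[C@@H](O)CC[C@H]1[C@]1(CO[Si](c3ccccc3)(c3ccccc3)C(C)(C)C)CC[C@H](O[Si](C)(C)C(C)(C)C)[C@@](C)(C(=O)OC)[C@H]1[C@@H]2C(=O)OC | intermediate
24 | terminal alkyne, 13-OH | C#CC[C@]12C[C@@H](O)CC[C@H]1[C@]1(CO[Si](c3ccccc3)(c3ccccc3)C(C)(C)C)CC[C@H](O[Si](C)(C)C(C)(C)C)[C@@](C)(C(=O)OC)[C@H]1[C@@H]2C(=O)OC | intermediate
25 | C13 O-(imidazol-1-ylthiocarbonyl) alkyne | C#CC[C@]12C[C@@H](OC(=S)n3ccnc3)CC[C@H]1[C@]1(CO[Si](c3ccccc3)(c3ccccc3)C(C)(C)C)CC[C@H](O[Si](C)(C)C(C)(C)C)[C@@](C)(C(=O)OC)[C@H]1[C@@H]2C(=O)OC | intermediate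
26 | tetracyclic exo-methylene diester, 3β-OTBS, 20-OTBDPS | C=C1C[C@]23C[C@H]1CC[C@H]2[C@]1(CO[Si](c4ccccc4)(c4ccccc4)C(C)(C)C)CC[C@H](O[Si](C)(C)C(C)(C)C)[C@@](C)(C(=O)OC)[C@H]1[C@@H]3C(=O)OC | intermediate
27 | 3β,20-diol dimethyl ester | C=C1C[C@]23C[C@H]1CC[C@H]2[C@]1(CO)CC[C@H](O)[C@@](C)(C(=O)OC)[C@H]1[C@@H]3C(=O)OC | intermediate
28 | dimethyl 3β-hydroxy-20-oxogibberell-16-ene-7,19-dioate (dimethyl ester of the target) | C=C1C[C@]23C[C@H]1CC[C@H]2[C@]1(C=O)CC[C@H](O)[C@@](C)(C(=O)OC)[C@H]1[C@@H]3C(=O)OC | intermediate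
29 | 3β-hydroxy-20-oxogibberell-16-ene-7,19-dioic acid (the target gibberellin) | C=C1C[C@]23C[C@H]1CC[C@H]2[C@]1(C=O)CC[C@H](O)[C@@](C)(C(=O)O)[C@H]1[C@@H]3C(=O)O | target

**Total step count:** 21. **Longest linear sequence:** 20 steps (steps 1–6 and 8–21; step 7 prepares the side-chain ester 12).

**Steps most likely to fail**

Step 13 (key step). The cycloaddition may run mainly through the exo-tether mode, which gives a trans B/C junction, or add to the other diene face, because the chair of ring A twists the three-atom tether against the endo geometry. Fallback: the same triene 20 is cyclised to 21 by a rhodium-catalysed [4+2] reaction ([Rh(cod)2]SbF6, a monovalent rhodium catalyst, CH2Cl2, 40 °C). This known diene–ene cycloaddition proceeds through oxidative cyclisation to a rhodacycle and reductive elimination, so the ring fusion is set in a stepwise metallacycle and not in a boat-like pericyclic transition state. It sets out from 20, returns at 21 and makes no new compound.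

Step 8. Facial discrimination at C5 between the two substituents on C10 may be poor, and 1,2-addition of the dienolate may compete. Fallback: the stereocontrol element is changed to a much larger cyclic acetal. The detour sets out from 6 and returns at 18. Aldehyde 6 is acetalised with 2,2-dimethylpropane-1,3-diol (TsOH, benzene, water removal) to the 5,5-dimethyl-1,3-dioxan-2-yl enone F1. F1 is iodinated (I2, pyridine) to the iodoenone F2 and methoxycarbonylated (CO, MeOH, Pd(OAc)2, PPh3, Et3N) to the alkylidene β-keto ester F3. Michael addition of dienolate 13 followed by methylation gives the β-keto diester F4. Reduction with K[HB(s-Bu)3] and silylation in the flask give the 3β-silyl ether F5, and acid hydrolysis (TsOH, wet acetone, 50 °C) releases aldehyde 18.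

Step 19. The freed 20-hydroxyl may attack the neighbouring axial C19 ester and close the 19,20-lactone before it can be oxidised. Fallback: the lactone is made on purpose and the hydroxy ester is then released under neutral alkylating conditions. The detour sets out from 26 and returns at 28. Bu4NF (THF, 0 °C → rt) removes the primary silyl ether, and the alkoxide closes onto C19 to give the 3β-silyloxy 19,20-lactone 7-methyl ester F6. KOH (aqueous MeOH, reflux) opens the lactone and hydrolyses the C7 ester to the dipotassium 20-hydroxy dicarboxylate F7, which is kept basic. MeI (KHCO3, DMF, 0 °C → rt) alkylates both carboxylates to the 3β-silyloxy 20-hydroxy dimethyl ester F8, which is oxidised at once (TEMPO, PhI(OAc)2, CH2Cl2) to the 3β-silyloxy 20-aldehyde F9. HF·pyridine (THF, rt) then removes the 3β-silyl ether to give 28.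

**Further compounds**

F0 | step 13 | none | none
F1 | step 8 | (R)-4-(5,5-dimethyl-1,3-dioxan-2-yl)-4-(TBDPS-oxymethyl)cyclohex-2-en-1-one | CC1(C)COC(OC1)[C@]2(CO[Si](c3ccccc3)(c3ccccc3)C(C)(C)C)CCC(=O)C=C2
F2 | step 8 | 2-iodo derivative of F1 | CC1(C)COC(OC1)[C@]2(CO[Si](c3ccccc3)(c3ccccc3)C(C)(C)C)CCC(=O)C(I)=C2
F3 | step 8 | 2-methoxycarbonyl derivative of F1 | CC1(C)COC(OC1)[C@]2(CO[Si](c3ccccc3)(c3ccccc3)C(C)(C)C)CCC(=O)C(C(=O)OC)=C2
F4 | step 8 | Michael/methylation product with dioxane acetal | CC1(C)COC(OC1)[C@]2(CO[Si](c3ccccc3)(c3ccccc3)C(C)(C)C)CCC(=O)[C@@](C)(C(=O)OC)[C@H]2[C@@H](C(=C)CCOCc1ccccc1)C(=O)OC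
F5 | step 8 | 3β-OTBS derivative with dioxane acetal | CC1(C)COC(OC1)[C@]2(CO[Si](c3ccccc3)(c3ccccc3)C(C)(C)C)CC[C@H](O[Si](C)(C)C(C)(C)C)[C@@](C)(C(=O)OC)[C@H]2[C@@H](C(=C)CCOCc1ccccc1)C(=O)OC
F6 | step 19 | 3β-OTBS 19,20-lactone 7-methyl ester | C=C1C[C@]23C[C@H]1CC[C@H]2[C@]1(COC5=O)CC[C@H](O[Si](C)(C)C(C)(C)C)[C@]5(C)[C@H]1[C@@H]3C(=O)OC
F7 | step 19 | dipotassium 3β-OTBS 20-hydroxy 7,19-dicarboxylate | C=C1C[C@]23C[C@H]1CC[C@H]2[C@]1(CO)CC[C@H](O[Si](C)(C)C(C)(C)C)[C@@](C)(C(=O)[O-])[C@H]1[C@@H]3C(=O)[O-].[K+].[K+]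
F8 | step 19 | 3β-OTBS 20-hydroxy dimethyl ester | C=C1C[C@]23C[C@H]1CC[C@H]2[C@]1(CO)CC[C@H](O[Si](C)(C)C(C)(C)C)[C@@](C)(C(=O)OC)[C@H]1[C@@H]3C(=O)OC
F9 | step 19 | 3β-OTBS 20-oxo dimethyl ester | C=C1C[C@]23C[C@H]1CC[C@H]2[C@]1(C=O)CC[C@H](O[Si](C)(C)C(C)(C)C)[C@@](C)(C(=O)OC)[C@H]1[C@@H]3C(=O)OC
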